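**Plan**
- The target is an achiral chain of six benzene rings joined by five ether oxygens and carrying fifteen phenols. The rings are lettered A (2,4,6-trihydroxyphenyl end) to F (3,4,5-trihydroxyphenyl end), and all fifteen phenols travel as methyl ethers.
- Retrosynthetic cuts: first the fifteen O–CH3 bonds; then four diaryl ether bonds, each between a hindered phenol oxygen and an unhindered aryl carbon (ring D oxygen to ring E, ring C oxygen to ring D, ring B oxygen to ring C, ring E oxygen to ring F); last, ring A itself at its two C–C bonds between positions 2 and 3 and between positions 5 and 6.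
- Enabling feature: ring A is a phloroglucinol whose ether-bearing position 1 lies between the hydroxylated positions 2 and 6, so position 1 maps onto the central carbon of an aryloxymalonate, positions 2 and 6 onto its ester carbons, and positions 3, 4 and 5 onto carbons 2, 3 and 4 of 3-oxopentanedioate.
- Forward order: ring B phenol → aryloxymalonate (ether bond to ring A made by SN2 at an sp3 carbon) → ring A by Claisen–Dieckmann annulation → decarboxylation, methylation, debenzylation → ring C (Ullmann) → ring D (Ullmann with a bromo aldehyde, then Baeyer–Villiger to the phenol at position 2 of ring D) → preformed ring E–F bromide (Ullmann) → global demethylation.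
- Stereochemistry: the target has no stereocentre and none has to be set.

Key step: step 4

Remark on ring positions: positions are given in words. In ring A, position 1 is the ether carbon. In rings B, C and E, position 1 carries the oxygen on the ring A side and position 4 the oxygen on the ring F side. In ring D, position 1 carries the oxygen to ring C and position 2 the oxygen to ring E. In ring F, position 1 is the ether carbon.
Remark on reagents: dimethyl chloromalonate is used for the malonate ether because it transfers halogen to electron-rich phenoxides less readily than the bromide. Compounds 1, 2, 6, 8, 15, 19 and 25 are taken as purchased.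

Step 1
Reactants: 1 syringaldehyde; 2 benzyl bromide
Product: 3 4-(benzyloxy)-3,5-dimethoxybenzaldehyde
Conditions: K2CO3, DMF, 60 °C
Reagents that add atoms: none
Why: Williamson ether synthesis on the acidic 2,6-dimethoxyphenol installs the one hydrogenolysable group that will later free the oxygen at position 4 of ring B.

Step 2
Reactants: 3 4-(benzyloxy)-3,5-dimethoxybenzaldehyde
Product: 5 4-(benzyloxy)-3,5-dimethoxyphenol, via aryl formate 4 (not isolated)
Conditions: mCPBA, CH2Cl2, 0 °C to rt; then cat. K2CO3, MeOH, rt
Reagents that add atoms: mCPBA (3-chloroperoxybenzoic acid), OOC(=O)c1cccc(Cl)c1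
Why: Baeyer–Villiger (Dakin-type) oxidation, in which the electron-rich trioxygenated aryl group migrates in preference to hydride, gives the formate, and K2CO3-catalysed methanolysis should release the phenol at position 1 of ring B.

Step 3
Reactants: 5 4-(benzyloxy)-3,5-dimethoxyphenol; 6 dimethyl chloromalonate
Product: 7 dimethyl 2-[4-(benzyloxy)-3,5-dimethoxyphenoxy]malonate
Conditions: K2CO3, acetone, reflux
Reagents that add atoms: none
Why: SN2 O-alkylation of an unhindered phenoxide by a halomalonate, the standard route to aryloxymalonates, forms the ether bond between the ring B oxygen and the future position 1 of ring A at an sp3 carbon before ring A exists.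

Step 4
Reactants: 7 dimethyl 2-[4-(benzyloxy)-3,5-dimethoxyphenoxy]malonate; 8 dimethyl 3-oxopentanedioate
Product: 10 dimethyl 5-[4-(benzyloxy)-3,5-dimethoxyphenoxy]-2,4,6-trihydroxyisophthalate, via acyclic Claisen triester 9 (not isolated)
Conditions: NaOMe (3 equiv), MeOH, reflux; MeOH distilled off and the salt heated in xylene at 130–140 °C; then cold 1 M HCl
Reagents that add atoms: none
Why: Proposed new method: NaOMe converts 8 into the enolate of its doubly activated methylene at carbon 2, which acylates one ester of 7 (crossed Claisen, forming the bond between positions 2 and 3 of ring A) to give triester 9, whose remaining methylene (carbon 4 of the former ketodiester) then attacks the second malonate ester (Dieckmann, forming the bond between positions 6 and 5 of ring A); loss of two methanol and enolisation of the cyclohexanetrione, possible because the former malonate carbon keeps one hydrogen, should deliver the aromatic triol as its sodium salt. The closest known reaction type is the Claisen–Dieckmann cyclocondensation of unsubstituted dialkyl malonates with dialkyl 3-oxopentanedioates to 2,4,6-trihydroxyisophthalates, together with the NaOMe-mediated double acylation of amidines by 2-aryloxymalonates; a 2-aryloxymalonate has not been used in the carbocyclic version. Ring A closes in a 6-exo-trig mode, the enolate carbon attacking an ester carbonyl that lies outside the forming ring. No stereocentre results, because every ring carbon ends up aromatic. The step needs C- over O-acylation and crossed over self-condensation of 8: under NaOMe all acylations are reversible, so pyranones and self-condensation adducts of 8 can reopen, 7 has a single α-hydrogen and so cannot give a stable self-Claisen product, and its α-aryloxy group raises the electrophilicity of both esters. Distilling off methanol and the stability of the phloroglucinolate should pull the equilibria toward 10, while the benzyl and diaryl ethers are inert to NaOMe.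

Step 5
Reactants: 10 dimethyl 5-[4-(benzyloxy)-3,5-dimethoxyphenoxy]-2,4,6-trihydroxyisophthalate
Product: 12 2-[4-(benzyloxy)-3,5-dimethoxyphenoxy]benzene-1,3,5-triol, via isophthalic diacid 11 (not isolated)
Conditions: 2 M NaOH (aq), reflux, Ar; then HCl to pH 1, 70 °C
Reagents that add atoms: none
Why: Ester saponification followed by decarboxylation, which 2,4,6-trihydroxybenzoic acids undergo readily through their β-keto acid tautomers on acidification and warming, should leave the benzyl and diaryl ethers untouched.

Step 6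
Reactants: 12 2-[4-(benzyloxy)-3,5-dimethoxyphenoxy]benzene-1,3,5-triol
Product: 13 2-[4-(benzyloxy)-3,5-dimethoxyphenoxy]-1,3,5-trimethoxybenzene
Conditions: Me2SO4, K2CO3, acetone, reflux
Reagents that add atoms: dimethyl sulfate, COS(=O)(=O)OC
Why: Exhaustive Williamson O-methylation with dimethyl sulfate and K2CO3 in acetone, the conditions that favour O- over C-methylation of phloroglucinols, masks ring A for the later CuI-mediated couplings.

Step 7
Reactants: 13 2-[4-(benzyloxy)-3,5-dimethoxyphenoxy]-1,3,5-trimethoxybenzene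
Product: 14 2,6-dimethoxy-4-(2,4,6-trimethoxyphenoxy)phenol
Conditions: H2 (1 atm), 10% Pd/C, EtOAc–MeOH, rt
Reagents that add atoms: none
Why: Catalytic hydrogenolysis cleaves only the benzyl ether and so frees the hydroxyl at position 4 of ring B, methyl and diaryl ethers being stable.

Step 8
Reactants: 15 4-bromo-2,6-dimethoxyphenol; 2 benzyl bromide
Product: 16 2-(benzyloxy)-5-bromo-1,3-dimethoxybenzene
Conditions: K2CO3, DMF, 60 °C
Reagents that add atoms: none
Why: Williamson benzylation gives the ring C building block, with its bromide at the unhindered position 1 of ring C and the oxygen at position 4 temporarily masked.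

Step 9
Reactants: 14 2,6-dimethoxy-4-(2,4,6-trimethoxyphenoxy)phenol; 16 2-(benzyloxy)-5-bromo-1,3-dimethoxybenzene
Product: 17 2-{4-[4-(benzyloxy)-3,5-dimethoxyphenoxy]-3,5-dimethoxyphenoxy}-1,3,5-trimethoxybenzene
Conditions: CuI (10 mol%), picolinic acid (20 mol%), K3PO4, DMSO, 100 °C, Ar
Reagents that add atoms: none
Why: Ullmann diaryl ether synthesis with the CuI–picolinic acid system, which is established for doubly ortho-substituted phenols and electron-rich aryl bromides, should join the hindered oxygen at position 4 of ring B to the unhindered position 1 of ring C.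

Step 10
Reactants: 17 2-{4-[4-(benzyloxy)-3,5-dimethoxyphenoxy]-3,5-dimethoxyphenoxy}-1,3,5-trimethoxybenzene
Product: 18 4-[2,6-dimethoxy-4-(2,4,6-trimethoxyphenoxy)phenoxy]-2,6-dimethoxyphenol
Conditions: H2 (1 atm), 10% Pd/C, EtOAc–MeOH, rt
Reagents that add atoms: none
Why: Hydrogenolysis of the single benzyl ether, as in step 7, frees the hydroxyl at position 4 of ring C.

Step 11
Reactants: 19 5-bromo-1,2,3-trimethoxybenzene
Product: 21 6-bromo-2,3,4-trimethoxybenzaldehyde, via α-chloro ether 20 (not isolated)
Conditions: Cl2CHOMe, TiCl4, CH2Cl2, −10 to 0 °C; then ice-water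
Reagents that add atoms: dichloromethyl methyl ether, COC(Cl)Cl; water, O
Why: Rieche formylation can give only one regioisomer because the two free positions of 19 are equivalent (each ortho to bromine and para to a methoxy group), and the chloro ether is hydrolysed to the aldehyde on work-up.

Step 12
Reactants: 18 4-[2,6-dimethoxy-4-(2,4,6-trimethoxyphenoxy)phenoxy]-2,6-dimethoxyphenol; 21 6-bromo-2,3,4-trimethoxybenzaldehyde
Product: 22 6-{4-[2,6-dimethoxy-4-(2,4,6-trimethoxyphenoxy)phenoxy]-2,6-dimethoxyphenoxy}-2,3,4-trimethoxybenzaldehyde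
Conditions: CuI (10 mol%), picolinic acid (20 mol%), K3PO4, DMSO, 90 °C, Ar
Reagents that add atoms: none
Why: Ullmann coupling in which the ortho-formyl group activates the C–Br bond should arylate the hindered oxygen at position 4 of ring C with position 1 of ring D, the aldehyde being kept as the latent oxygen at position 2 of ring D.

Step 13
Reactants: 22 6-{4-[2,6-dimethoxy-4-(2,4,6-trimethoxyphenoxy)phenoxy]-2,6-dimethoxyphenoxy}-2,3,4-trimethoxybenzaldehyde
Product: 24 6-{4-[2,6-dimethoxy-4-(2,4,6-trimethoxyphenoxy)phenoxy]-2,6-dimethoxyphenoxy}-2,3,4-trimethoxyphenol, via aryl formate 23 (not isolated)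
Conditions: mCPBA (1.2 equiv), CH2Cl2, 0 °C; then cat. K2CO3, MeOH, rt
Reagents that add atoms: mCPBA (3-chloroperoxybenzoic acid), OOC(=O)c1cccc(Cl)c1
Why: Baeyer–Villiger oxidation of the 2,6-dioxygenated benzaldehyde, whose aryl group migrates readily, should outrun peracid attack on the methoxylated rings at 0 °C, and mild methanolysis then exposes the phenol at position 2 of ring D.

Step 14
Reactants: 15 4-bromo-2,6-dimethoxyphenol; 25 3,4,5-trimethoxyphenylboronic acid
Product: 26 5-bromo-1,3-dimethoxy-2-(3,4,5-trimethoxyphenoxy)benzene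
Conditions: Cu(OAc)2 (1 equiv, reoxidised by air), pyridine, 4 Å molecular sieves, CH2Cl2, air, rt
Reagents that add atoms: none
Why: Chan–Lam–Evans oxidative coupling of a phenol with an arylboronic acid runs at room temperature, where the aryl bromide of 15 is inert, and so should give the ring E–F bromide in one step.

Step 15
Reactants: 24 6-{4-[2,6-dimethoxy-4-(2,4,6-trimethoxyphenoxy)phenoxy]-2,6-dimethoxyphenoxy}-2,3,4-trimethoxyphenol; 26 5-bromo-1,3-dimethoxy-2-(3,4,5-trimethoxyphenoxy)benzene
Product: 27 2-[4-(4-{2-[3,5-dimethoxy-4-(3,4,5-trimethoxyphenoxy)phenoxy]-3,4,5-trimethoxyphenoxy}-3,5-dimethoxyphenoxy)-3,5-dimethoxyphenoxy]-1,3,5-trimethoxybenzene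
Conditions: CuI (20 mol%), picolinic acid (40 mol%), K3PO4, DMSO, 110 °C, Ar
Reagents that add atoms: none
Why: Ullmann diaryl ether synthesis as in step 9, with the unhindered bromide at position 1 of ring E as electrophile and the phenoxide at position 2 of ring D as nucleophile, should complete the six-ring skeleton.

Step 16
Reactants: 27 2-[4-(4-{2-[3,5-dimethoxy-4-(3,4,5-trimethoxyphenoxy)phenoxy]-3,4,5-trimethoxyphenoxy}-3,5-dimethoxyphenoxy)-3,5-dimethoxyphenoxy]-1,3,5-trimethoxybenzene
Product: 28 2-[4-(4-{2-[3,5-dihydroxy-4-(3,4,5-trihydroxyphenoxy)phenoxy]-3,4,5-trihydroxyphenoxy}-3,5-dihydroxyphenoxy)-3,5-dihydroxyphenoxy]benzene-1,3,5-triol (CNP0175585.0)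
Conditions: BBr3 (30 equiv), CH2Cl2, −78 °C to rt; then H2O, 0 °C, Ar
Reagents that add atoms: none
Why: Lewis acid cleavage of aryl methyl ethers with BBr3, which leaves diaryl ether bonds intact, should remove all fifteen methyl groups, and work-up under argon protects the polyphenol.

**Compound list**
1 | syringaldehyde (4-hydroxy-3,5-dimethoxybenzaldehyde) | COc1cc(C=O)cc(OC)c1O | starting material
2 | benzyl bromide | BrCc1ccccc1 | starting material
3 | 4-(benzyloxy)-3,5-dimethoxybenzaldehyde | COc1cc(C=O)cc(OC)c1OCc1ccccc1 | intermediate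
4 | 4-(benzyloxy)-3,5-dimethoxyphenyl formate (formed in the flask) | COc1cc(OC=O)cc(OC)c1OCc1ccccc1 | intermediate
5 | 4-(benzyloxy)-3,5-dimethoxyphenol | COc1cc(O)cc(OC)c1OCc1ccccc1 | intermediate
6 | dimethyl chloromalonate | COC(=O)C(Cl)C(=O)OC | starting material
7 | dimethyl 2-[4-(benzyloxy)-3,5-dimethoxyphenoxy]malonate | COC(=O)C(Oc1cc(OC)c(OCc2ccccc2)c(OC)c1)C(=O)OC | intermediate
8 | dimethyl 3-oxopentanedioate | COC(=O)CC(=O)CC(=O)OC | starting material
9 | dimethyl 2-[4-(benzyloxy)-3,5-dimethoxyphenoxy]-4-(methoxycarbonyl)-3,5-dioxoheptanedioate (acyclic Claisen triester, mixture of stereoisomers and enol forms, formed in the flask) | COC(=O)CC(=O)C(C(=O)OC)C(=O)C(Oc1cc(OC)c(OCc2ccccc2)c(OC)c1)C(=O)OC | intermediate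
10 | dimethyl 5-[4-(benzyloxy)-3,5-dimethoxyphenoxy]-2,4,6-trihydroxyisophthalate | COC(=O)c1c(O)c(C(=O)OC)c(O)c(Oc2cc(OC)c(OCc3ccccc3)c(OC)c2)c1O | intermediate
11 | 5-[4-(benzyloxy)-3,5-dimethoxyphenoxy]-2,4,6-trihydroxyisophthalic acid (formed in the flask) | OC(=O)c1c(O)c(C(O)=O)c(O)c(Oc2cc(OC)c(OCc3ccccc3)c(OC)c2)c1O | intermediate
12 | 2-[4-(benzyloxy)-3,5-dimethoxyphenoxy]benzene-1,3,5-triol | Oc1cc(O)c(Oc2cc(OC)c(OCc3ccccc3)c(OC)c2)c(O)c1 | intermediate
13 | 2-[4-(benzyloxy)-3,5-dimethoxyphenoxy]-1,3,5-trimethoxybenzene | COc1cc(OC)c(Oc2cc(OC)c(OCc3ccccc3)c(OC)c2)c(OC)c1 | intermediate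
14 | 2,6-dimethoxy-4-(2,4,6-trimethoxyphenoxy)phenol | COc1cc(OC)c(Oc2cc(OC)c(O)c(OC)c2)c(OC)c1 | intermediate
15 | 4-bromo-2,6-dimethoxyphenol | COc1cc(Br)cc(OC)c1O | starting material
16 | 2-(benzyloxy)-5-bromo-1,3-dimethoxybenzene | COc1cc(Br)cc(OC)c1OCc1ccccc1 | intermediate
17 | 2-{4-[4-(benzyloxy)-3,5-dimethoxyphenoxy]-3,5-dimethoxyphenoxy}-1,3,5-trimethoxybenzene | COc1cc(OC)c(Oc2cc(OC)c(Oc3cc(OC)c(OCc4ccccc4)c(OC)c3)c(OC)c2)c(OC)c1 | intermediate
18 | 4-[2,6-dimethoxy-4-(2,4,6-trimethoxyphenoxy)phenoxy]-2,6-dimethoxyphenol | COc1cc(OC)c(Oc2cc(OC)c(Oc3cc(OC)c(O)c(OC)c3)c(OC)c2)c(OC)c1 | intermediate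
19 | 5-bromo-1,2,3-trimethoxybenzene | COc1cc(Br)cc(OC)c1OC | starting material
20 | 1-bromo-2-[chloro(methoxy)methyl]-3,4,5-trimethoxybenzene (racemic α-chloro ether, formed in the flask) | COC(Cl)c1c(Br)cc(OC)c(OC)c1OC | intermediate
21 | 6-bromo-2,3,4-trimethoxybenzaldehyde | COc1cc(Br)c(C=O)c(OC)c1OC | intermediate
22 | 6-{4-[2,6-dimethoxy-4-(2,4,6-trimethoxyphenoxy)phenoxy]-2,6-dimethoxyphenoxy}-2,3,4-trimethoxybenzaldehyde | COc1cc(OC)c(Oc2cc(OC)c(Oc3cc(OC)c(Oc4cc(OC)c(OC)c(OC)c4C=O)c(OC)c3)c(OC)c2)c(OC)c1 | intermediate
23 | 6-{4-[2,6-dimethoxy-4-(2,4,6-trimethoxyphenoxy)phenoxy]-2,6-dimethoxyphenoxy}-2,3,4-trimethoxyphenyl formate (formed in the flask) | COc1cc(OC)c(Oc2cc(OC)c(Oc3cc(OC)c(Oc4cc(OC)c(OC)c(OC)c4OC=O)c(OC)c3)c(OC)c2)c(OC)c1 | intermediate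
24 | 6-{4-[2,6-dimethoxy-4-(2,4,6-trimethoxyphenoxy)phenoxy]-2,6-dimethoxyphenoxy}-2,3,4-trimethoxyphenol | COc1cc(OC)c(Oc2cc(OC)c(Oc3cc(OC)c(Oc4cc(OC)c(OC)c(OC)c4O)c(OC)c3)c(OC)c2)c(OC)c1 | intermediate
25 | 3,4,5-trimethoxyphenylboronic acid | COc1cc(B(O)O)cc(OC)c1OC | starting material
26 | 5-bromo-1,3-dimethoxy-2-(3,4,5-trimethoxyphenoxy)benzene | COc1cc(Br)cc(OC)c1Oc1cc(OC)c(OC)c(OC)c1 | intermediate
27 | 2-[4-(4-{2-[3,5-dimethoxy-4-(3,4,5-trimethoxyphenoxy)phenoxy]-3,4,5-trimethoxyphenoxy}-3,5-dimethoxyphenoxy)-3,5-dimethoxyphenoxy]-1,3,5-trimethoxybenzene (pentadecamethyl ether of 28) | COc1cc(OC)c(Oc2cc(OC)c(Oc3cc(OC)c(Oc4cc(OC)c(OC)c(OC)c4Oc4cc(OC)c(Oc5cc(OC)c(OC)c(OC)c5)c(OC)c4)c(OC)c3)c(OC)c2)c(OC)c1 | intermediate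
28 | 2-[4-(4-{2-[3,5-dihydroxy-4-(3,4,5-trihydroxyphenoxy)phenoxy]-3,4,5-trihydroxyphenoxy}-3,5-dihydroxyphenoxy)-3,5-dihydroxyphenoxy]benzene-1,3,5-triol (CNP0175585.0) | Oc1cc(O)c(Oc2cc(O)c(Oc3cc(O)c(Oc4cc(O)c(O)c(O)c4Oc4cc(O)c(Oc5cc(O)c(O)c(O)c5)c(O)c4)c(O)c3)c(O)c2)c(O)c1 | target

Total step count: 16 (steps 8, 11 and 14 prepare the building blocks for ring C, ring D and rings E–F).
Longest linear sequence: 13 steps (steps 1–7, 9, 10, 12, 13, 15, 16).

**Steps most likely to fail**

Step 4 (labelled above). Self-condensation of the ketodiester may outrun acylation of the hindered and largely enolised aryloxymalonate, and O-acylation may drain material into lactones that fail to reopen. The fallback sets out from bromide 16 and rejoins the route at 13, using only known chemistry. Commercial 2,4,6-trimethoxybenzaldehyde would be oxidised with mCPBA in CH2Cl2 to 2,4,6-trimethoxyphenyl formate F1, which is methanolysed (cat. K2CO3, MeOH) to 2,4,6-trimethoxyphenol F2. Ullmann coupling of F2 with 16 (CuI, picolinic acid, K3PO4, DMSO, 100 °C), the same kind of coupling as step 9, should then give 13 directly. The ether between rings A and B is thus formed at the unhindered position 1 of ring B, and ring A is bought instead of built; steps 7 to 16 follow unchanged.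

Step 15. Arylation at the doubly flanked oxygen at position 2 of ring D may be too slow at 110 °C, so that reductive loss of bromine from the partner and oxidative degradation of the electron-rich phenoxide take over. The fallback sets out from bromide 26 (with phenol 24) and rejoins the route at 27. Bromine–lithium exchange on 26 (n-BuLi, THF, −78 °C) would give [3,5-dimethoxy-4-(3,4,5-trimethoxyphenoxy)phenyl]lithium F3, which is trapped with B(OiPr)3 and hydrolysed with dilute HCl to [3,5-dimethoxy-4-(3,4,5-trimethoxyphenoxy)phenyl]boronic acid F4. Chan–Lam–Evans coupling of F4 with 24 (Cu(OAc)2, pyridine, 4 Å molecular sieves, CH2Cl2, air, rt) should form the ether bond between rings D and E oxidatively at room temperature, replacing the halide-based coupling by a boron-based one.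

Step 16. Cleavage of fifteen methyl ethers may stop short, and the liberated pyrogallol and hydroxyhydroquinone rings may oxidise in air during isolation. The fallback sets out from 27 and rejoins the route at 28 by capture and release. After the BBr3 treatment and an aqueous quench under argon, the crude polyphenol would be acetylated without purification (Ac2O, pyridine, DMAP, rt) to the pentadecaacetate of 28 F5. This ester should be stable to air and silica, so it can be chromatographed and separated from under-cleaved material, which is returned to BBr3. Acid-catalysed methanolysis of F5 (HCl generated from AcCl in degassed MeOH, rt) followed by evaporation should deliver 28 with only volatile co-products.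

**Further compounds**
F1 | step 4 | 2,4,6-trimethoxyphenyl formate | COc1cc(OC)c(OC=O)c(OC)c1
F2 | step 4 | 2,4,6-trimethoxyphenol | COc1cc(OC)c(O)c(OC)c1
F3 | step 15 | [3,5-dimethoxy-4-(3,4,5-trimethoxyphenoxy)phenyl]lithium | [Li]c1cc(OC)c(Oc2cc(OC)c(OC)c(OC)c2)c(OC)c1
F4 | step 15 | [3,5-dimethoxy-4-(3,4,5-trimethoxyphenoxy)phenyl]boronic acid | COc1cc(B(O)O)cc(OC)c1Oc1cc(OC)c(OC)c(OC)c1
F5 | step 16 | pentadecaacetate of 28 | CC(=O)Oc1cc(OC(C)=O)c(Oc2cc(OC(C)=O)c(Oc3cc(OC(C)=O)c(Oc4cc(OC(C)=O)c(OC(C)=O)c(OC(C)=O)c4Oc4cc(OC(C)=O)c(Oc5cc(OC(C)=O)c(OC(C)=O)c(OC(C)=O)c5)c(OC(C)=O)c4)c(OC(C)=O)c3)c(OC(C)=O)c2)c(OC(C)=O)c1
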